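## Structural features

The target 16 is a 2-arylbenzofuran. A benzo ring A (C3a, C4 to C7, C7a) is fused to a furan (O1, C2, C3); C2 carries ring B (4-hydroxy-2-methoxyphenyl) through an aryl–heteroaryl C–C bond and C3 carries a formyl group. Ring A has a free hydroxyl on C4, a 3-methylbut-2-enyl (prenyl) chain on C5 and a methoxy group on C6, so only C7 keeps a hydrogen and the oxygens on C4, C6 and C7a form a phloroglucinol pattern. There is no stereocentre, and the prenyl double bond ends in two identical methyl groups, so nothing configurational has to be set. All problems are of regio- and chemoselectivity.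

The fragile groups are the aldehyde (reducible, peri to the C4 hydroxyl), the prenyl alkene (hydrogenation, oxidants, acid-induced closure onto the C4 hydroxyl to a chroman) and two oxidisable phenols that must be told apart from each other and from two methyl ethers. The real difficulty is the fully substituted furan, with an aryl group on C2 and a carbon at the aldehyde level on C3, beside a ring A in which prenyl must go to C5 alone and not to C7 or ring B.

The key step uses the fact that C2 is bonded to O1 and ring B while C3 is bonded to C3a and the formyl carbon. C2 can therefore be the carboxyl carbon of a ring B benzoate esterified to the ring A oxygen that becomes O1, and C3 the carbonyl carbon of an ortho acetyl group, so reductive union of the two carbonyl carbons makes C2=C3 and the furan together. Two further features help: the oxygens destined for C4 and C7a are equivalent in a symmetric 2,6-dihydroxyacetophenone, and C5 is the only hydrogen-bearing carbon ortho to the C4 oxygen, hence the only possible terminus of a Claisen shift.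

## Logic of the disconnections

**16 to 15.** The O–H of ring B is traced back to an O–Si bond. The ring B phenol has to stay masked while the C4 oxygen is alkylated and while DDQ is used, and a bulky silyl ether can be removed by fluoride, which leaves aldehyde, prenyl alkene and the ortho-prenyl phenol alone. The skeleton is unchanged, but the two phenols become distinguishable. The forward step must be non-acidic and buffered.

**15 to 14.** The C5–CH2 bond of the prenyl chain is cut by a retro-Claisen operation, which moves the five-carbon unit onto the C4 oxygen as a tertiary 1,1-dimethylallyl ether. C5 is the only ortho carbon of that oxygen with a hydrogen, so the sigmatropic shift cannot deliver to C7 or to ring B. A C–C bond to a crowded arene carbon is exchanged for an O–C bond. The forward step needs neutral thermal conditions and the tertiary, not the primary, allyl ether.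

**14 to 13, then to 10 and 11.** The vinyl group is traced to an ethynyl group, and the bond between the C4 oxygen and the tertiary carbon is then cut. A tertiary allyl ether cannot be made by direct substitution, whereas the propargylic ester 12 made from 11 reacts at its tertiary carbon through a copper allenylidene. All five prenyl carbons then come from a bulk alkynol. The forward steps must alkylate a phenol that is hydrogen-bonded to the peri formyl group in 10, and must stop the hydrogenation at the alkene.

**10 to 9.** The C4 O–H is traced to an O–benzyl bond. This oxygen needs a group that survives low-valent titanium and DDQ and is orthogonal to the silyl ether on ring B. The forward hydrogenolysis has to spare the aldehyde.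

**9 to 8.** The formyl group is traced to a methyl group, a change of oxidation level only. An oxygenated carbon next to the ketone would be cleaved in the reductive coupling, whereas a methyl group is inert there. Its C–H bonds are activated afterwards by O1 and ring B through C2=C3. The forward oxidation must stop at the aldehyde and must be run before the phenols are freed and the prenyl group is present.

**8 to 7.** The C2=C3 bond is cut and both carbons become carbonyl carbons: C2 the ester carbon, C3 the ketone carbon. The furan opens and O1 becomes the phenolic oxygen of an aryl ester. The aryl–furan connection never has to be made by cross-coupling, because rings A and B are joined through an ester. The forward step must couple two electrophilic carbons reductively, within one molecule, with the ketone reduced first.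

**7 to 2 and 5, through 6.** The ester C–O bond is cut. This is the simplest union of the two halves. The forward step must acylate a hydrogen-bonded phenol without base-induced acyl migration to carbon.

**2 to 1, and 5 to 3 through 4.** In 2 the O–benzyl bond is cut. Because 1 is symmetric, mono-etherification raises no regiochemical question and decides which oxygen becomes O1 and which the C4 oxygen. In 5 the O–Si bond is cut. The forward step must silylate the phenol and leave the acid free, which is done through the bis-silyl compound 4 and selective hydrolysis of its silyl ester.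

## Other disconnections considered

**Alternative 1:** Ring A is taken apart at C4–C5, C6–C7 and C3a–C4. This leaves a furan, methyl 5-(2-diazoacetyl)-2-[2-methoxy-4-(triisopropylsilyloxy)phenyl]furan-3-carboxylate A1, and an ynol ether, 1-methoxy-5-methylhex-4-en-1-yne A2.

- **Forward step.** Light would convert A1 by Wolff rearrangement into a furylketene, which adds to A2 in a [2+2] sense. The cyclobutenone opens to a dienylketene, and six-electron closure onto the free furan β-carbon followed by tautomerisation would give the benzofuran ester A3.
- **In favour.** Pentasubstituted ring A would be formed in one operation with hydroxyl, prenyl and methoxy in the right order. The order follows from the polarisation of A2, whose prenyl-bearing carbon bonds to the ketene carbonyl carbon that becomes C4. The C4 hydroxyl appears free, with no benzyl group and no Claisen sequence; on this point the alternative is better than the chosen plan.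
- **Against.** C3 arrives as an ester and needs reduction and re-oxidation beside a free peri phenol and the prenyl alkene. A2 is a skipped enyne ynol ether that must be made and is prone to isomerisation. A1 needs a separate synthesis of a trisubstituted furan plus a diazo transfer. The closure has to break furan aromaticity for a moment.
- **Comparison.** On structure it solves the ring A substitution directly, whereas the chosen plan buys ring A and adds prenyl late. On mechanism it is a cascade of four pericyclic events against one reductive coupling; both are regiochemically unambiguous, so they are equal there. On step economy it needs about three steps after the key step against six, but clearly more before it, so the total is not expected to be shorter and the starting materials are less accessible.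

**Alternative 2:** The C2–ring B bond and the C3–formyl bond are cut together. The pieces are 4,6-dimethoxybenzofuran A4, the ring B boronic ester 2-[2-methoxy-4-(triisopropylsilyloxy)phenyl]-4,4,5,5-tetramethyl-1,3,2-dioxaborolane A5, and the chloroiminium salt N-(chloromethylidene)-N-methylmethanaminium chloride A6.

- **Forward step.** A4 is lithiated at C2 with n-BuLi and added to A5 to give a boronate. A6 attacks C3 while ring B shifts from boron to C2. NaBO3 work-up removes boron, restores the furan and frees the aldehyde, giving A7.
- **In favour.** It is the shortest route to the 2-aryl-3-formyl furan. The aldehyde arrives at the right oxidation level, so no benzylic oxidation is needed, and no reducing metal is used; on both points it is better than the chosen plan.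
- **Against.** A7 has a methyl ether on C4. The route then depends on removing one of three aryl methyl ethers selectively, for example with BCl3 directed by the peri aldehyde, with the silyl ether present. The migrating group is an ortho-substituted aryl group, and the electrophile must reach C3 next to the C4 methoxy group.
- **Comparison.** On structure the late prenyl sequence is the same, so the two are equal. On mechanism the metallate shift has less support on this substrate class than the keto ester coupling. On step economy the alternative would probably be one or two steps shorter if the demethylation is selective; that single step carries the risk which benzyl protection removes in the chosen plan.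

**Alternative 3:** O1–C7a and C3–C3a are cut. The pieces are the symmetric aryne precursor 5-methoxy-2-(trimethylsilyl)-1,3-phenylene bis(trifluoromethanesulfonate) A8 and the ring B iodonium ylide methyl 3-[2-methoxy-4-(methoxymethoxy)phenyl]-3-oxo-2-(phenyl-λ3-iodanylidene)propanoate A9.

- **Forward step.** CsF releases the aryne from A8. The ylide oxygen adds to the aryne carbon remote from the remaining triflate, and the aryl anion next to the triflate captures the ylide carbon with loss of iodobenzene, giving the benzofuran ester A10.
- **In favour.** Both furan bonds form under mild, metal-free conditions in a convergent step. The symmetric A8 can give only one aryne, and the triflate directs the regiochemistry. The C4 oxygen is differentiated from the start as a triflate, which is the equal of the benzyl differentiation in the chosen plan.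
- **Against.** The triflate must be cleaved to the phenol. The C3 ester needs reduction and re-oxidation. The methoxymethyl group must finally be removed with acid beside the ortho-prenyl phenol, which invites chroman formation. A8 needs a multi-step preparation.
- **Comparison.** On structure both plans unite ring B with ring A through oxygen and close the furan, so they are equal. On mechanism the ester redox is more predictable than a benzylic oxidation (a point for the alternative), while the acidic last step is worse than fluoride. On step economy about eight steps follow the key step against six, and the route is longer before it.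

Key step: step 4

Assumption: benzofuran numbering (O1, C2, C3, C3a, C4 to C7, C7a) is used throughout, ring A is the benzo ring and ring B the aryl group on C2; compounds 1, 3 and 11 and all reagents are taken to be commercially available.

## Route

Step 1
Reactants: 1 1-(2,6-dihydroxy-4-methoxyphenyl)ethanone
Product: 2 1-[2-(benzyloxy)-6-hydroxy-4-methoxyphenyl]ethanone
Conditions: BnBr (1.0 equiv), K2CO3 (1.1 equiv), acetone, reflux
Reagents that add atoms: benzyl bromide, BrCc1ccccc1
Why: Williamson ether synthesis on a symmetric bis-phenol, so only one mono-ether is possible; after the first alkylation the remaining hydroxyl is locked in a hydrogen bond to the ketone and is much less nucleophilic, which should hold the reaction at the mono-ether.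

Step 2
Reactants: 3 4-hydroxy-2-methoxybenzoic acid
Product: 5 2-methoxy-4-(triisopropylsilyloxy)benzoic acid, via triisopropylsilyl 2-methoxy-4-(triisopropylsilyloxy)benzoate 4 (not isolated)
Conditions: i-Pr3SiCl (2.3 equiv), imidazole, DMF, rt; then K2CO3, THF/MeOH/H2O, rt; 1 M HCl to pH 3
Reagents that add atoms: triisopropylsilyl chloride, CC(C)[Si](Cl)(C(C)C)C(C)C
Why: Silylation of both acidic hydroxyls followed by selective solvolysis; the silyl ester is an activated acyl derivative and is cleaved by mild aqueous carbonate far faster than the hindered aryl triisopropylsilyl ether.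

Step 3
Reactants: 5 2-methoxy-4-(triisopropylsilyloxy)benzoic acid; 2 1-[2-(benzyloxy)-6-hydroxy-4-methoxyphenyl]ethanone
Product: 7 2-acetyl-3-(benzyloxy)-5-methoxyphenyl 2-methoxy-4-(triisopropylsilyloxy)benzoate, via 2-methoxy-4-(triisopropylsilyloxy)benzoyl chloride 6 (not isolated)
Conditions: 5, (COCl)2, DMF (cat.), CH2Cl2, 0 °C to rt, evaporate; then 2, Et3N, DMAP (cat.), CH2Cl2, 0 °C to rt
Reagents that add atoms: none
Why: Acid chloride formation under Vilsmeier-type catalysis, then DMAP-catalysed O-acylation (nucleophilic catalysis), which is strong enough for a hydrogen-bonded phenol. The weak amine base avoids the Baker–Venkataraman acyl shift, and benzyl and silyl ethers are untouched.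

Step 4
Reactants: 7 2-acetyl-3-(benzyloxy)-5-methoxyphenyl 2-methoxy-4-(triisopropylsilyloxy)benzoate
Product: 8 4-(benzyloxy)-6-methoxy-2-[2-methoxy-4-(triisopropylsilyloxy)phenyl]-3-methylbenzofuran
Conditions: TiCl3 (5 equiv), Zn dust (10 equiv), DME, reflux (pre-reduction); then 7 in DME added slowly at reflux
Reagents that add atoms: none
Why: Zinc reduces TiCl3 to low-valent titanium, which transfers electrons to the aryl ketone of 7, the more easily reduced of the two carbonyl groups, to give a titanium-bound ketyl at the future C3. This carbon adds to the ester carbonyl carbon held in the ortho position, a 5-exo-trig closure that forms the C2–C3 bond and a cyclic titanium 1,2-diolate. Stepwise C–O cleavage on the oxophilic titanium then removes both oxygens and leaves the C2=C3 double bond, driven by strong Ti–O bonds and by aromatisation to the furan. The closest known reaction type is the intramolecular McMurry-type keto ester coupling of 2-acyloxyaryl ketones to 2,3-disubstituted benzofurans with TiCl3 and zinc. No stereocentre is formed. The step needs the ketone to react before the ester and ring closure to outrun intermolecular pinacol coupling; the ortho tether secures both, the two ortho substituents flanking the ketone hinder dimerisation, and slow addition to the pre-formed reagent keeps the substrate dilute. The ketone carbon carries only a methyl group, so no reductive C–heteroatom cleavage competes, and benzyl, methyl and aryl silyl ethers are inert to this reagent.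

Step 5
Reactants: 8 4-(benzyloxy)-6-methoxy-2-[2-methoxy-4-(triisopropylsilyloxy)phenyl]-3-methylbenzofuran
Product: 9 4-(benzyloxy)-6-methoxy-2-[2-methoxy-4-(triisopropylsilyloxy)phenyl]benzofuran-3-carbaldehyde
Conditions: DDQ (2.2 equiv), 1,4-dioxane/H2O, rt
Reagents that add atoms: water, O
Why: DDQ benzylic oxidation: hydride abstraction from the 3-methyl group gives a cation stabilised through C2=C3 by O1 and the electron-rich ring B, water traps it, and a second equivalent of DDQ takes the hydroxymethyl compound to the aldehyde. The formyl group then deactivates the system, so oxidation should stop there; benzyl and silyl ethers tolerate DDQ at room temperature.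

Step 6
Reactants: 9 4-(benzyloxy)-6-methoxy-2-[2-methoxy-4-(triisopropylsilyloxy)phenyl]benzofuran-3-carbaldehyde
Product: 10 4-hydroxy-6-methoxy-2-[2-methoxy-4-(triisopropylsilyloxy)phenyl]benzofuran-3-carbaldehyde
Conditions: H2 (1 atm), 10% Pd/C, EtOAc, rt, stopped after one equivalent of H2
Reagents that add atoms: none
Why: Catalytic hydrogenolysis of an aryl benzyl ether, which in a non-protic solvent at atmospheric pressure is faster than reduction of the conjugated heteroaryl aldehyde (a vinylogous formate); the silyl ether is inert.

Step 7
Reactants: 10 4-hydroxy-6-methoxy-2-[2-methoxy-4-(triisopropylsilyloxy)phenyl]benzofuran-3-carbaldehyde; 11 2-methylbut-3-yn-2-ol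
Product: 13 6-methoxy-2-[2-methoxy-4-(triisopropylsilyloxy)phenyl]-4-[(2-methylbut-3-yn-2-yl)oxy]benzofuran-3-carbaldehyde, via 2-methylbut-3-yn-2-yl trifluoroacetate 12 (not isolated)
Conditions: 11, (CF3CO)2O, DBU, MeCN, −5 °C; then 10, DBU, CuCl2·2H2O (cat.), MeCN, 0 °C to rt
Reagents that add atoms: none
Why: Copper-catalysed propargylic etherification: the copper acetylide of 12 ionises to a copper allenylidene and the phenoxide adds at the tertiary carbon, so only the tertiary propargyl ether can form. DBU converts the phenol into its anion and so breaks the hydrogen bond to the peri aldehyde, and the ring B phenol is masked, so only the C4 oxygen reacts.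

Step 8
Reactants: 13 6-methoxy-2-[2-methoxy-4-(triisopropylsilyloxy)phenyl]-4-[(2-methylbut-3-yn-2-yl)oxy]benzofuran-3-carbaldehyde
Product: 14 6-methoxy-2-[2-methoxy-4-(triisopropylsilyloxy)phenyl]-4-[(2-methylbut-3-en-2-yl)oxy]benzofuran-3-carbaldehyde
Conditions: H2 (1 atm), Pd/CaCO3 poisoned with Pb(OAc)2, quinoline, EtOAc, rt
Reagents that add atoms: none
Why: Lindlar semihydrogenation of a terminal alkyne; the poisoned palladium surface and quinoline stop the reduction at the vinyl group and leave the aldehyde and the furan double bond alone.

Step 9
Reactants: 14 6-methoxy-2-[2-methoxy-4-(triisopropylsilyloxy)phenyl]-4-[(2-methylbut-3-en-2-yl)oxy]benzofuran-3-carbaldehyde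
Product: 15 4-hydroxy-6-methoxy-2-[2-methoxy-4-(triisopropylsilyloxy)phenyl]-5-(3-methylbut-2-en-1-yl)benzofuran-3-carbaldehyde
Conditions: o-xylene, 130 °C, sealed tube
Reagents that add atoms: none
Why: Aromatic Claisen rearrangement: the [3,3] shift goes to C5, the only ortho carbon that bears hydrogen (the other is the ring fusion carbon C3a), and enolisation restores the phenol. Allyl inversion turns the 1,1-dimethylallyl ether into the 3-methylbut-2-enyl chain, and the geminal methyl groups lower the temperature needed.

Step 10
Reactants: 15 4-hydroxy-6-methoxy-2-[2-methoxy-4-(triisopropylsilyloxy)phenyl]-5-(3-methylbut-2-en-1-yl)benzofuran-3-carbaldehyde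
Product: 16 4-hydroxy-2-(4-hydroxy-2-methoxyphenyl)-6-methoxy-5-(3-methylbut-2-en-1-yl)benzofuran-3-carbaldehyde
Conditions: Bu4NF, AcOH, THF, 0 °C
Reagents that add atoms: none
Why: Fluoride-induced cleavage of an aryl silyl ether, driven by the strength of the Si–F bond; the acetic acid buffer keeps the medium near neutral, so neither the aldehyde nor the ortho-prenyl phenol is exposed to strong base or acid.

## Compound list

1 | 1-(2,6-dihydroxy-4-methoxyphenyl)ethanone (2',6'-dihydroxy-4'-methoxyacetophenone) | CC(=O)c1c(O)cc(OC)cc1O | starting material
2 | 1-[2-(benzyloxy)-6-hydroxy-4-methoxyphenyl]ethanone | CC(=O)c1c(O)cc(OC)cc1OCc1ccccc1 | intermediate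
3 | 4-hydroxy-2-methoxybenzoic acid | COc1cc(O)ccc1C(=O)O | starting material
4 | triisopropylsilyl 2-methoxy-4-(triisopropylsilyloxy)benzoate | COc1cc(O[Si](C(C)C)(C(C)C)C(C)C)ccc1C(=O)O[Si](C(C)C)(C(C)C)C(C)C | intermediate
5 | 2-methoxy-4-(triisopropylsilyloxy)benzoic acid | COc1cc(O[Si](C(C)C)(C(C)C)C(C)C)ccc1C(=O)O | intermediate
6 | 2-methoxy-4-(triisopropylsilyloxy)benzoyl chloride | COc1cc(O[Si](C(C)C)(C(C)C)C(C)C)ccc1C(=O)Cl | intermediate
7 | 2-acetyl-3-(benzyloxy)-5-methoxyphenyl 2-methoxy-4-(triisopropylsilyloxy)benzoate | CC(=O)c1c(OCc2ccccc2)cc(OC)cc1OC(=O)c1ccc(O[Si](C(C)C)(C(C)C)C(C)C)cc1OC | intermediate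
8 | 4-(benzyloxy)-6-methoxy-2-[2-methoxy-4-(triisopropylsilyloxy)phenyl]-3-methylbenzofuran | Cc1c(-c2ccc(O[Si](C(C)C)(C(C)C)C(C)C)cc2OC)oc2cc(OC)cc(OCc3ccccc3)c12 | intermediate
9 | 4-(benzyloxy)-6-methoxy-2-[2-methoxy-4-(triisopropylsilyloxy)phenyl]benzofuran-3-carbaldehyde | O=Cc1c(-c2ccc(O[Si](C(C)C)(C(C)C)C(C)C)cc2OC)oc2cc(OC)cc(OCc3ccccc3)c12 | intermediate
10 | 4-hydroxy-6-methoxy-2-[2-methoxy-4-(triisopropylsilyloxy)phenyl]benzofuran-3-carbaldehyde | O=Cc1c(-c2ccc(O[Si](C(C)C)(C(C)C)C(C)C)cc2OC)oc2cc(OC)cc(O)c12 | intermediate
11 | 2-methylbut-3-yn-2-ol | CC(C)(O)C#C | starting material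
12 | 2-methylbut-3-yn-2-yl trifluoroacetate | CC(C)(OC(=O)C(F)(F)F)C#C | intermediate
13 | 6-methoxy-2-[2-methoxy-4-(triisopropylsilyloxy)phenyl]-4-[(2-methylbut-3-yn-2-yl)oxy]benzofuran-3-carbaldehyde | O=Cc1c(-c2ccc(O[Si](C(C)C)(C(C)C)C(C)C)cc2OC)oc2cc(OC)cc(OC(C)(C)C#C)c12 | intermediate
14 | 6-methoxy-2-[2-methoxy-4-(triisopropylsilyloxy)phenyl]-4-[(2-methylbut-3-en-2-yl)oxy]benzofuran-3-carbaldehyde | O=Cc1c(-c2ccc(O[Si](C(C)C)(C(C)C)C(C)C)cc2OC)oc2cc(OC)cc(OC(C)(C)C=C)c12 | intermediate
15 | 4-hydroxy-6-methoxy-2-[2-methoxy-4-(triisopropylsilyloxy)phenyl]-5-(3-methylbut-2-en-1-yl)benzofuran-3-carbaldehyde | O=Cc1c(-c2ccc(O[Si](C(C)C)(C(C)C)C(C)C)cc2OC)oc2cc(OC)c(CC=C(C)C)c(O)c12 | intermediate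
16 | 4-hydroxy-2-(4-hydroxy-2-methoxyphenyl)-6-methoxy-5-(3-methylbut-2-en-1-yl)benzofuran-3-carbaldehyde | COc1cc(O)ccc1-c1oc2cc(OC)c(CC=C(C)C)c(O)c2c1C=O | target

## Step count and risk

Total step count: 10. Longest linear sequence: 9 steps (from 3 through steps 2 to 10; from 1 through steps 1 and 3 to 10 it is also 9).

**Step 4 (key step).** The most likely failure is that the crowded, twisted ketone is reduced to the alcohol or couples between two molecules, or that the aryl ester is cleaved by the Lewis-acidic, reducing medium before the C–C bond forms; the electron-rich ester carbonyl is a poor acceptor. Fallback, from 2 back to 8: the C2=C3 bond is made by an intramolecular Wittig reaction on the same ester carbonyl. NaBH4 in MeOH reduces 2 to racemic 3-(benzyloxy)-2-(1-hydroxyethyl)-5-methoxyphenol F1. Ph3P·HBr in MeCN converts it, through the ortho-quinone methide, into racemic {1-[2-(benzyloxy)-6-hydroxy-4-methoxyphenyl]ethyl}triphenylphosphonium bromide F2. Heating F2 with 6 and Et3N in toluene acylates the phenol to give racemic (1-{2-(benzyloxy)-4-methoxy-6-[2-methoxy-4-(triisopropylsilyloxy)benzoyloxy]phenyl}ethyl)triphenylphosphonium bromide F3, whose ylide closes onto the ester carbonyl and gives 8.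

**Step 7.** Incomplete O-alkylation is the main risk, because the C4 phenol is hydrogen-bonded to the peri formyl group and flanked on both sides, while 12 can be lost by elimination or hydrolysis. Fallback, from 8 back to 14: the order is changed so that the phenol is alkylated before the aldehyde exists.
- Hydrogenolysis of 8 (H2, Pd/C, EtOAc) gives 6-methoxy-2-[2-methoxy-4-(triisopropylsilyloxy)phenyl]-3-methylbenzofuran-4-ol F4.
- The same copper-catalysed reaction with 12 gives 6-methoxy-2-[2-methoxy-4-(triisopropylsilyloxy)phenyl]-3-methyl-4-[(2-methylbut-3-yn-2-yl)oxy]benzofuran F5.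
- Semihydrogenation over Pd/CaCO3 poisoned with Pb(OAc)2 gives 6-methoxy-2-[2-methoxy-4-(triisopropylsilyloxy)phenyl]-3-methyl-4-[(2-methylbut-3-en-2-yl)oxy]benzofuran F6.
- DDQ in wet dioxane then oxidises the 3-methyl group of F6; the ether has no hydrogen on its oxygen-bearing carbon, so it should resist DDQ. This gives 14.

**Step 5.** Oxidative degradation of the very electron-rich ring A, attack on the benzyl ether, or stalling at the hydroxymethyl stage may occur, because DDQ acts through the arene π system as a whole. Fallback, from 8 back to 9: Riley oxidation with SeO2 in dioxane at reflux. This acts on the methyl group of the C2=C3 unit by an ene reaction and a [2,3] shift, so it does not depend on the oxidation potential of the arene. No new compound arises (F0).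

**Step 9.** The tertiary allyl ether may ionise and lose the C5 unit, the rearranged ortho-prenyl phenol may cyclise to a chroman if traces of acid are present, or an abnormal Claisen product may form on prolonged heating. Fallback, from 10 back to 15: prenyl is built from an allyl group.
- Allyl bromide and K2CO3 in DMF give 4-(allyloxy)-6-methoxy-2-[2-methoxy-4-(triisopropylsilyloxy)phenyl]benzofuran-3-carbaldehyde F7.
- Claisen rearrangement in N,N-diethylaniline at 190 °C, again possible only to C5, gives 5-allyl-4-hydroxy-6-methoxy-2-[2-methoxy-4-(triisopropylsilyloxy)phenyl]benzofuran-3-carbaldehyde F8.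
- Cross-metathesis with 2-methylbut-2-ene and second-generation Grubbs catalyst in CH2Cl2 gives 15.

**Step 6.** Over-reduction of the aldehyde to the alcohol or methyl compound, or saturation of the furan double bond, may accompany slow debenzylation. Fallback, from 9 back to 10: Lewis-acid debenzylation with BCl3 and pentamethylbenzene in CH2Cl2 at −78 °C. Coordination to the peri aldehyde assists cleavage of the C4 benzyl ether and the scavenger takes up the benzyl cation, while the methyl ethers and the silyl ether are expected to survive at this temperature. No new compound arises (F0).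

## Further compounds

F1 | step 4 | 3-(benzyloxy)-2-(1-hydroxyethyl)-5-methoxyphenol (racemic) | CC(O)c1c(O)cc(OC)cc1OCc1ccccc1
F2 | step 4 | {1-[2-(benzyloxy)-6-hydroxy-4-methoxyphenyl]ethyl}triphenylphosphonium bromide (racemic) | CC(c1c(O)cc(OC)cc1OCc1ccccc1)[P+](c1ccccc1)(c1ccccc1)c1ccccc1.[Br-]
F3 | step 4 | (1-{2-(benzyloxy)-4-methoxy-6-[2-methoxy-4-(triisopropylsilyloxy)benzoyloxy]phenyl}ethyl)triphenylphosphonium bromide (racemic) | CC(c1c(OC(=O)c2ccc(O[Si](C(C)C)(C(C)C)C(C)C)cc2OC)cc(OC)cc1OCc1ccccc1)[P+](c1ccccc1)(c1ccccc1)c1ccccc1.[Br-]
F4 | step 7 | 6-methoxy-2-[2-methoxy-4-(triisopropylsilyloxy)phenyl]-3-methylbenzofuran-4-ol | Cc1c(-c2ccc(O[Si](C(C)C)(C(C)C)C(C)C)cc2OC)oc2cc(OC)cc(O)c12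
F5 | step 7 | 6-methoxy-2-[2-methoxy-4-(triisopropylsilyloxy)phenyl]-3-methyl-4-[(2-methylbut-3-yn-2-yl)oxy]benzofuran | Cc1c(-c2ccc(O[Si](C(C)C)(C(C)C)C(C)C)cc2OC)oc2cc(OC)cc(OC(C)(C)C#C)c12
F6 | step 7 | 6-methoxy-2-[2-methoxy-4-(triisopropylsilyloxy)phenyl]-3-methyl-4-[(2-methylbut-3-en-2-yl)oxy]benzofuran | Cc1c(-c2ccc(O[Si](C(C)C)(C(C)C)C(C)C)cc2OC)oc2cc(OC)cc(OC(C)(C)C=C)c12
F0 | step 5 | none | none
F7 | step 9 | 4-(allyloxy)-6-methoxy-2-[2-methoxy-4-(triisopropylsilyloxy)phenyl]benzofuran-3-carbaldehyde | O=Cc1c(-c2ccc(O[Si](C(C)C)(C(C)C)C(C)C)cc2OC)oc2cc(OC)cc(OCC=C)c12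
F8 | step 9 | 5-allyl-4-hydroxy-6-methoxy-2-[2-methoxy-4-(triisopropylsilyloxy)phenyl]benzofuran-3-carbaldehyde | O=Cc1c(-c2ccc(O[Si](C(C)C)(C(C)C)C(C)C)cc2OC)oc2cc(OC)c(CC=C)c(O)c12
F0 | step 6 | none | none
A1 | alternative 1 | methyl 5-(2-diazoacetyl)-2-[2-methoxy-4-(triisopropylsilyloxy)phenyl]furan-3-carboxylate | COC(=O)c1cc(C(=O)C=[N+]=[N-])oc1-c1ccc(O[Si](C(C)C)(C(C)C)C(C)C)cc1OC
A2 | alternative 1 | 1-methoxy-5-methylhex-4-en-1-yne | COC#CCC=C(C)C
A3 | alternative 1 | methyl 4-hydroxy-6-methoxy-5-(3-methylbut-2-enyl)-2-[2-methoxy-4-(triisopropylsilyloxy)phenyl]benzofuran-3-carboxylate | COC(=O)c1c(-c2ccc(O[Si](C(C)C)(C(C)C)C(C)C)cc2OC)oc2cc(OC)c(CC=C(C)C)c(O)c12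
A4 | alternative 2 | 4,6-dimethoxybenzofuran | COc1cc(OC)c2ccoc2c1
A5 | alternative 2 | 2-[2-methoxy-4-(triisopropylsilyloxy)phenyl]-4,4,5,5-tetramethyl-1,3,2-dioxaborolane | COc1cc(O[Si](C(C)C)(C(C)C)C(C)C)ccc1B1OC(C)(C)C(C)(C)O1
A6 | alternative 2 | N-(chloromethylidene)-N-methylmethanaminium chloride | C[N+](C)=CCl.[Cl-]
A7 | alternative 2 | 4,6-dimethoxy-2-[2-methoxy-4-(triisopropylsilyloxy)phenyl]benzofuran-3-carbaldehyde | COc1cc(OC)c2c(C=O)c(-c3ccc(O[Si](C(C)C)(C(C)C)C(C)C)cc3OC)oc2c1
A8 | alternative 3 | 5-methoxy-2-(trimethylsilyl)-1,3-phenylene bis(trifluoromethanesulfonate) | COc1cc(OS(=O)(=O)C(F)(F)F)c([Si](C)(C)C)c(OS(=O)(=O)C(F)(F)F)c1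
A9 | alternative 3 | methyl 3-[2-methoxy-4-(methoxymethoxy)phenyl]-3-oxo-2-(phenyl-λ3-iodanylidene)propanoate | COC(=O)[C-]([I+]c1ccccc1)C(=O)c1ccc(OCOC)cc1OC
A10 | alternative 3 | methyl 6-methoxy-2-[2-methoxy-4-(methoxymethoxy)phenyl]-4-(trifluoromethylsulfonyloxy)benzofuran-3-carboxylate | COC(=O)c1c(-c2ccc(OCOC)cc2OC)oc2cc(OC)cc(OS(=O)(=O)C(F)(F)F)c12
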